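The constants are hidden, but charges can be counted, so we count catalyst.

the same everywhere: left-handed substrate 0.10 M; right-handed substrate 0.10 M; free catalyst 9.4 mol%; added ligand 29 mM; impurity 4.1 mM
- zeta: partner 2.2 equiv; precatalyst 0.07 mol%; run made earlier
- gamma: partner 2.2 equiv; precatalyst 0.28 mol%; run made earlier
- Monday's: partner 2.20 equiv; precatalyst 0.14 mol%; time 10 min
- Tuesday's: partner 2.20 equiv; precatalyst 0.14 mol%; time 3.0 min

| run | time / min | right-handed substrate / % | left-handed substrate / % |
|---|---|---|---|
| zeta | 1.00 | 47.9 | 42.2 |
| zeta | 3.00 | 44.6 | 38.2 |
| zeta | 5.00 | 42.4 | 31.7 |
| zeta | 8.00 | 38.1 | 28.3 |
| gamma | 2.00 | 43.8 | 38.6 |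
| gamma | 4.00 | 41.2 | 35.8 |
| gamma | 6.00 | 40.2 | 32.3 |
| gamma | 8.00 | 39.1 | 31.7 |

(standard deviation of a reading: 1 percentage point)

- free catalyst is single-handed; left-handed substrate and right-handed substrate are mirror images of each other, charged as a racemate, each of them at the stated concentration
- steps under discussion: partner + free catalyst + left-handed substrate -> free catalyst + left-handed product; partner + free catalyst + right-handed substrate -> free catalyst + right-handed product; left-handed substrate + racemization catalyst <-> right-handed substrate + racemization catalyst; free catalyst + added ligand <-> idle complex; precatalyst -> racemization catalyst; free catalyst + impurity -> spent catalyst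
- an excess is the difference of the two amounts in percent of their sum
- an excess is below zero if the other one leads

* the flask that ends with the higher excess of right-handed substrate over left-handed substrate among what is left of the two, or "neither" when 2 percentage points or less lies between them (Monday's / Tuesday's / neither)
* excess of right-handed substrate over left-handed substrate among what is left of the two at the end, Monday's
* excess of right-handed substrate over left-handed substrate among what is left of the two at the end, Tuesday's

Monday's and Tuesday's flasks each hold 9.40 mM of free catalyst and 4.1 mM of impurity. Poisoning is an irreversible one-for-one step in which impurity is the limiting reagent. The added ligand binds reversibly, so it shares catalyst between free catalyst and idle complex without destroying it. What we carry from these two amounts is their difference, the surviving catalyst, which counts free catalyst and idle complex together: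

surviving catalyst = catalyst charged − impurity charged = 5.30 mM

The zeta readings are in line with a fast early loss of catalyst: the run lost 9.90% of the two substrates together by 1.00 min, then 7.3 percentage points more up to 3.00 min.

apparent turnovers (substrate reacted per surviving catalyst) by 3.00 min in zeta = 34.4 mM / 5.30 mM = 6.49

At that point the zeta readings give an excess of 7.73%, which is our figure for Tuesday's: the survivors and the time are the same, though the zeta run has half of Tuesday's precatalyst. Monday's runs to 10 min, and its precatalyst lies between that of zeta and gamma, so for Monday's we take the midpoint of the zeta and gamma excesses read at 8.00 min, 14.8% and 10.5%, which is 12.7%. Monday's should therefore lead.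

The forecast gives Monday's, with 13% for Monday's and 7.5% for Tuesday's, the latter on the ground that “Tuesday (3 min) is still early”.

Tuesday's gives 8.73% and Monday's 14.9%, so Monday's leads.

    partner + free catalyst + left-handed substrate → free catalyst + left-handed product (k = 2.72 L² mol⁻² s⁻¹)
    partner + free catalyst + right-handed substrate → free catalyst + right-handed product (k = 1.10 L² mol⁻² s⁻¹)
    left-handed substrate + racemization catalyst ⇌ right-handed substrate + racemization catalyst, rate k3*[racemization catalyst]*[left-handed substrate] forward; the back reaction follows from the equilibrium constant (k = 2.37 L mol⁻¹ s⁻¹)
    free catalyst + added ligand ⇌ idle complex (K = 87.2 L mol⁻¹, k = 0.290 L mol⁻¹ s⁻¹)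
    precatalyst → racemization catalyst (k = 0.0147 s⁻¹)
    free catalyst + impurity → spent catalyst (k = 83.4 L mol⁻¹ s⁻¹)

In Tuesday's, spent catalyst stands at 43.6%, the share we counted, and the apparent turnovers reach 7.26 by 3.00 min. For Tuesday's time, with the other charges held, we take the excess as proportional to the surviving catalyst. The neighbour of Tuesday's with 0.0070 M of impurity keeps 2.40 mM of surviving catalyst, which by this reckoning gives 3.95%. The neighbour flask gives 4.19%.

Readings and results are simulated from invented constants.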